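**Plan**

- Retrosynthesis: the chalcone C=C bond is cut first (aldol), then the aryl–acetyl bond, which leaves the central ring as a 2-alkyl-5-methoxyresorcinol with two equivalent free ring positions.
- Enabling feature: that benzene ring carries oxygen on C1, C3 and C5, one already a methyl ether para to the alkyl-bearing C2. Its six carbons and three oxygens therefore map onto an isomeric 6-alkyl-4-methoxy-2-pyrone (ring O and lactone C=O become the two hydroxyls), and the ring bond C1–C2 is the one cut.
- The pyrone is cut into methyl acetoacetate and a β-branched ester. The ester is cut at the Cβ–styryl bond (conjugate addition), at aryl–C7 (B-alkyl Suzuki) and at C2=C3 (olefination).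
- Forward: the chain is joined first (steps 1–4), then the pyrone ring is made (steps 5–7), then the benzene ring from the pyrone (step 8), then the acetyl group and the third aryl ring are added (steps 9–11) and the acetals removed (step 12).
- Stereochemistry: the single stereocentre comes from the (R)-BINAP–rhodium addition of the styryl group to the (E)-enoate. It is carried unchanged; the descriptor changes from S to R in step 8 only because the CIP priorities change. Both aryl-substituted double bonds are E, from the boron–Wittig olefination and the aldol dehydration.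

Key step: step 8

Assumption: 1, 2, 4, 7, 8 and 12 are taken as purchasable, and the methoxymethyl aryl ethers are taken to survive methoxide at 160 °C (any that is lost would be restored in step 9).

Step 1
Reactants: 1 pent-4-enal; 2 trimethyl phosphonoacetate
Product: 3 methyl (2E)-hepta-2,6-dienoate
Conditions: NaH, THF, 0 °C; then 1, 0 °C to rt
Reagents that add atoms: none
Why: Horner–Wadsworth–Emmons olefination of an unhindered aliphatic aldehyde with a stabilised phosphonate anion, which should give the (E)-enoate and leave the terminal alkene untouched.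

Step 2
Reactants: 3 methyl (2E)-hepta-2,6-dienoate; 4 1-bromo-4-(methoxymethoxy)benzene
Product: 6 methyl (2E)-7-[4-(methoxymethoxy)phenyl]hept-2-enoate, via alkylborane 5 (not isolated)
Conditions: 9-BBN, THF, 0 °C to rt; then 4, Pd(dppf)Cl2 (3 mol%), K3PO4 (aq), DMF, 60 °C
Reagents that add atoms: none
Why: 9-BBN hydroborates the monosubstituted alkene far faster than the conjugated enoate, and the resulting primary alkylborane undergoes B-alkyl Suzuki–Miyaura coupling with the aryl bromide under phosphate base, to which the acetal and the ester are inert.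

Step 3
Reactants: 7 4-(methoxymethoxy)benzaldehyde; 8 2,2'-methylenebis(4,4,5,5-tetramethyl-1,3,2-dioxaborolane)
Product: 10 2-{(E)-2-[4-(methoxymethoxy)phenyl]ethenyl}-4,4,5,5-tetramethyl-1,3,2-dioxaborolane, via lithiated diboronate 9 (not isolated)
Conditions: LiTMP (from 2,2,6,6-tetramethylpiperidine and n-BuLi), THF, 0 °C; then 7, −78 °C to rt; H2O
Reagents that add atoms: none
Why: Boron–Wittig olefination, in which the lithiated geminal diboronate adds to the aldehyde and the β-oxido boronate loses a borate by syn elimination, which for aryl aldehydes should favour the (E)-alkenylboronate.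

Step 4
Reactants: 6 methyl (2E)-7-[4-(methoxymethoxy)phenyl]hept-2-enoate; 10 (E)-styrylboronate
Product: 11 methyl (3S,4E)-3-{4-[4-(methoxymethoxy)phenyl]butyl}-5-[4-(methoxymethoxy)phenyl]pent-4-enoate
Conditions: Rh(acac)(C2H4)2 (3 mol%), (R)-BINAP [(R)-2,2'-bis(diphenylphosphino)-1,1'-binaphthyl] (3.3 mol%), K3PO4 (aq, 0.5 equiv), 1,4-dioxane/H2O 10:1, 80 °C
Reagents that add atoms: none
Why: Hayashi–Miyaura conjugate addition, in which the alkenyl group passes from boron to rhodium and inserts the enoate before the rhodium enolate is hydrolysed; by the quadrant model for BINAP the (R)-ligand should expose the re face of the α-carbon (si face of the β-carbon) of an (E)-enoate, which sets the (S) centre.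

Step 5
Reactants: 11 methyl ester from step 4; 12 methyl acetoacetate
Product: 14 methyl (7S,8E)-7-{4-[4-(methoxymethoxy)phenyl]butyl}-9-[4-(methoxymethoxy)phenyl]-3,5-dioxonon-8-enoate, via acetoacetate dianion 13 (not isolated)
Conditions: 12 (3 equiv), NaH, THF, 0 °C; n-BuLi, 0 °C; then 11, 0 °C to rt; cold 1 M HCl to pH 4
Reagents that add atoms: none
Why: Claisen-type acylation of the acetoacetate dianion at its terminal carbon by the methyl ester, run with excess dianion because the product is deprotonated as it forms; the stereocentre is β to the ester and cannot enolise.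

Step 6
Reactants: 14 3,5-dioxo ester
Product: 15 4-hydroxy-6-[(2S,3E)-2-{4-[4-(methoxymethoxy)phenyl]butyl}-4-[4-(methoxymethoxy)phenyl]but-3-en-1-yl]-2H-pyran-2-one
Conditions: DBU, toluene, reflux
Reagents that add atoms: none
Why: Base-mediated lactonisation, the usual fate of 3,5-dioxo esters: the enol oxygen of the 5-ketone attacks the ester and methanol is lost to give the 4-hydroxy-2-pyrone.

Step 7
Reactants: 15 4-hydroxy-2-pyrone
Product: 16 4-methoxy-6-[(2S,3E)-2-{4-[4-(methoxymethoxy)phenyl]butyl}-4-[4-(methoxymethoxy)phenyl]but-3-en-1-yl]-2H-pyran-2-one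
Conditions: Me2SO4, K2CO3, acetone, reflux
Reagents that add atoms: dimethyl sulfate, COS(=O)(=O)OC
Why: O-Methylation of the acidic vinylogous acid, which for 4-hydroxy-2-pyrones with dimethyl sulfate and carbonate is known to give mainly the 4-methoxy-2-pyrone and so differentiates this oxygen from the other two.

Step 8
Reactants: 16 4-methoxy-2-pyrone
Product: 18 the resorcinol 2-[(1E,3R)-1,7-bis[4-(methoxymethoxy)phenyl]hept-1-en-3-yl]-5-methoxybenzene-1,3-diol, via ring-opened keto ester 17 (not isolated)
Conditions: NaOMe (5 equiv), MeOH, sealed tube, 160 °C; then aq HCl to pH 5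
Reagents that add atoms: none
Why: Methoxide adds to the lactone carbonyl (C2) of 16 and the ring opens to the enolate of keto ester 17, in which the new methyl ester and the ketone arm stay on the same side of the methoxy-substituted double bond; the ketone enolate at the side-chain methylene (the carbon next to the stereocentre) then attacks the ester carbon, methoxide is expelled and the cyclohexadienone tautomerises to the resorcinol, so the new ring bond joins the alkyl-bearing carbon to a hydroxyl-bearing carbon. The closest known reaction type is the alkoxide-mediated isomerisation of 4-methoxy-6-methyl-2-pyrone to 5-methoxyresorcinol, an intramolecular Claisen (Dieckmann-type) condensation of the kind seen in biomimetic polyketide cyclisations. The benzene ring closes in a 6-(enolendo)-exo-trig mode. No stereocentre is formed; the existing one lies outside the six reacting atoms, cannot enolise (it is β to the ketone and only allylic) and should be carried through, the temperature being the main threat to it. The step needs C-acylation instead of O-acylation and survival of the one methyl ether: O-attack only regenerates 16, the more acidic methylene between ketone and enol ether can reach only a four-membered ring, methoxide exchange at the enol ether carbon is degenerate, and formation of the aromatic bis-phenoxide removes the product from all these equilibria.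

Step 9
Reactants: 18 resorcinol
Product: 19 2-[(1E,3R)-1,7-bis[4-(methoxymethoxy)phenyl]hept-1-en-3-yl]-5-methoxy-1,3-bis(methoxymethoxy)benzene
Conditions: NaH, MOMCl, DMF, 0 °C to rt
Reagents that add atoms: chloromethyl methyl ether, COCCl
Why: Williamson-type O-alkylation of the two phenoxides, which masks the acidic hydroxyls and installs the directing groups for the metalation that follows.

Step 10
Reactants: 19 bis(methoxymethyl) ether
Product: 21 1-{3-[(1E,3R)-1,7-bis[4-(methoxymethoxy)phenyl]hept-1-en-3-yl]-6-methoxy-2,4-bis(methoxymethoxy)phenyl}ethan-1-one, via aryllithium 20 (not isolated)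
Conditions: n-BuLi (1.1 equiv), THF, −20 to 0 °C; then MeC(O)N(OMe)Me, −78 to 0 °C; H2O
Reagents that add atoms: N-methoxy-N-methylacetamide, CC(=O)N(C)OC
Why: Directed ortho-metalation followed by Weinreb ketone synthesis: the ring C–H flanked by the methoxy group and one acetal oxygen is the kinetically most acidic site, the two such positions are equivalent by symmetry, and the chelated tetrahedral adduct releases the methyl ketone only on work-up.

Step 11
Reactants: 21 acetophenone; 7 4-(methoxymethoxy)benzaldehyde
Product: 22 (2E)-1-{3-[(1E,3R)-1,7-bis[4-(methoxymethoxy)phenyl]hept-1-en-3-yl]-6-methoxy-2,4-bis(methoxymethoxy)phenyl}-3-[4-(methoxymethoxy)phenyl]prop-2-en-1-one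
Conditions: KOH (aq), EtOH, rt
Reagents that add atoms: none
Why: Claisen–Schmidt condensation of the methyl ketone enolate with the non-enolisable aldehyde and E1cB dehydration to the (E)-enone; hydroxide at room temperature should touch neither the acetals nor the tertiary allylic centre.

Step 12
Reactants: 22 protected chalcone
Product: 23 (2E)-1-{3-[(1E,3R)-1,7-bis(4-hydroxyphenyl)hept-1-en-3-yl]-2,4-dihydroxy-6-methoxyphenyl}-3-(4-hydroxyphenyl)prop-2-en-1-one
Conditions: HCl (3 M aq), MeOH, rt to 40 °C
Reagents that add atoms: none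
Why: Acid-catalysed acetal exchange with methanol should remove the four methoxymethyl groups as dimethoxymethane, while the methyl ether, both alkenes and the stereocentre are expected to persist under these mild conditions.

**Compound list**

1 | pent-4-enal | C=CCCC=O | starting material
2 | trimethyl phosphonoacetate | COC(=O)CP(=O)(OC)OC | starting material
3 | methyl (2E)-hepta-2,6-dienoate | C=CCC/C=C/C(=O)OC | intermediate
4 | 1-bromo-4-(methoxymethoxy)benzene | COCOc1ccc(Br)cc1 | starting material
5 | methyl (2E)-7-(9-borabicyclo[3.3.1]nonan-9-yl)hept-2-enoate (formed in the flask) | COC(=O)/C=C/CCCCB1C2CCCC1CCC2 | intermediate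
6 | methyl (2E)-7-[4-(methoxymethoxy)phenyl]hept-2-enoate | COC(=O)/C=C/CCCCc1ccc(OCOC)cc1 | intermediate
7 | 4-(methoxymethoxy)benzaldehyde | COCOc1ccc(C=O)cc1 | starting material
8 | 2,2'-methylenebis(4,4,5,5-tetramethyl-1,3,2-dioxaborolane) | CC1(C)OB(CB2OC(C)(C)C(C)(C)O2)OC1(C)C | starting material
9 | [bis(4,4,5,5-tetramethyl-1,3,2-dioxaborolan-2-yl)methyl]lithium (formed in the flask) | [Li]C(B1OC(C)(C)C(C)(C)O1)B1OC(C)(C)C(C)(C)O1 | intermediate
10 | 2-{(E)-2-[4-(methoxymethoxy)phenyl]ethenyl}-4,4,5,5-tetramethyl-1,3,2-dioxaborolane | COCOc1ccc(/C=C/B2OC(C)(C)C(C)(C)O2)cc1 | intermediate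
11 | methyl (3S,4E)-3-{4-[4-(methoxymethoxy)phenyl]butyl}-5-[4-(methoxymethoxy)phenyl]pent-4-enoate | COC(=O)C[C@@H](/C=C/c1ccc(OCOC)cc1)CCCCc1ccc(OCOC)cc1 | intermediate
12 | methyl acetoacetate | COC(=O)CC(C)=O | starting material
13 | methyl acetoacetate dianion, sodium lithium 1-methoxybuta-1,3-diene-1,3-diolate (formed in the flask) | [Na+].[Li+].COC([O-])=CC([O-])=C | intermediate
14 | methyl (7S,8E)-7-{4-[4-(methoxymethoxy)phenyl]butyl}-9-[4-(methoxymethoxy)phenyl]-3,5-dioxonon-8-enoate | COC(=O)CC(=O)CC(=O)C[C@@H](/C=C/c1ccc(OCOC)cc1)CCCCc1ccc(OCOC)cc1 | intermediate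
15 | 4-hydroxy-6-[(2S,3E)-2-{4-[4-(methoxymethoxy)phenyl]butyl}-4-[4-(methoxymethoxy)phenyl]but-3-en-1-yl]-2H-pyran-2-one | O=c1cc(O)cc(C[C@@H](/C=C/c2ccc(OCOC)cc2)CCCCc2ccc(OCOC)cc2)o1 | intermediate
16 | 4-methoxy-6-[(2S,3E)-2-{4-[4-(methoxymethoxy)phenyl]butyl}-4-[4-(methoxymethoxy)phenyl]but-3-en-1-yl]-2H-pyran-2-one | COc1cc(C[C@@H](/C=C/c2ccc(OCOC)cc2)CCCCc2ccc(OCOC)cc2)oc(=O)c1 | intermediate
17 | methyl (2E,7S,8E)-3-methoxy-7-{4-[4-(methoxymethoxy)phenyl]butyl}-9-[4-(methoxymethoxy)phenyl]-5-oxonona-2,8-dienoate (formed in the flask, present as its enolate) | COC(=O)/C=C(/OC)CC(=O)C[C@@H](/C=C/c1ccc(OCOC)cc1)CCCCc1ccc(OCOC)cc1 | intermediate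
18 | 2-[(1E,3R)-1,7-bis[4-(methoxymethoxy)phenyl]hept-1-en-3-yl]-5-methoxybenzene-1,3-diol | COc1cc(O)c([C@@H](/C=C/c2ccc(OCOC)cc2)CCCCc2ccc(OCOC)cc2)c(O)c1 | intermediate
19 | 2-[(1E,3R)-1,7-bis[4-(methoxymethoxy)phenyl]hept-1-en-3-yl]-5-methoxy-1,3-bis(methoxymethoxy)benzene | COCOc1cc(OC)cc(OCOC)c1[C@@H](/C=C/c1ccc(OCOC)cc1)CCCCc1ccc(OCOC)cc1 | intermediate
20 | {3-[(1E,3R)-1,7-bis[4-(methoxymethoxy)phenyl]hept-1-en-3-yl]-6-methoxy-2,4-bis(methoxymethoxy)phenyl}lithium (formed in the flask) | COCOc1c([Li])c(OC)cc(OCOC)c1[C@@H](/C=C/c1ccc(OCOC)cc1)CCCCc1ccc(OCOC)cc1 | intermediate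
21 | 1-{3-[(1E,3R)-1,7-bis[4-(methoxymethoxy)phenyl]hept-1-en-3-yl]-6-methoxy-2,4-bis(methoxymethoxy)phenyl}ethan-1-one | COCOc1c(C(C)=O)c(OC)cc(OCOC)c1[C@@H](/C=C/c1ccc(OCOC)cc1)CCCCc1ccc(OCOC)cc1 | intermediate
22 | (2E)-1-{3-[(1E,3R)-1,7-bis[4-(methoxymethoxy)phenyl]hept-1-en-3-yl]-6-methoxy-2,4-bis(methoxymethoxy)phenyl}-3-[4-(methoxymethoxy)phenyl]prop-2-en-1-one | COCOc1c(C(=O)/C=C/c2ccc(OCOC)cc2)c(OC)cc(OCOC)c1[C@@H](/C=C/c1ccc(OCOC)cc1)CCCCc1ccc(OCOC)cc1 | intermediate
23 | (2E)-1-{3-[(1E,3R)-1,7-bis(4-hydroxyphenyl)hept-1-en-3-yl]-2,4-dihydroxy-6-methoxyphenyl}-3-(4-hydroxyphenyl)prop-2-en-1-one | COc1cc(O)c([C@@H](/C=C/c2ccc(O)cc2)CCCCc2ccc(O)cc2)c(O)c1C(=O)/C=C/c1ccc(O)cc1 | target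

**Step count**

Total steps: 12. Longest linear sequence: 11 steps (1 → 3 → 6 → 11 → 14 → 15 → 16 → 18 → 19 → 21 → 22 → 23).

**Steps most likely to fail**

Step 8. Methoxide may cleave the open keto ester at the ketone (a retro-Claisen fragmentation that would return ester 11) faster than the branched enolate closes. At 160 °C the base may also move the styryl double bond or erode the stereocentre. The fallback buys the arene instead of building it and joins it to the chain with copper. It sets out from 6 and 4. Ester 6 is converted with MeNHOMe·HCl and i-PrMgCl into the Weinreb amide F1. The Grignard reagent of 4 (Mg, THF) turns F1 into the aryl enone F2. Corey–Bakshi–Shibata reduction (BH3·SMe2, B-methyl oxazaborolidine from diphenylprolinol, enantiomer chosen for the S product) gives the (S)-allylic alcohol F3, and picolinic acid with DCC and DMAP gives the picolinate F4. Commercial 5-methoxyresorcinol is protected (NaH, MOMCl) as 1-methoxy-3,5-bis(methoxymethoxy)benzene F5. F5 is lithiated between its two acetal oxygens (n-BuLi), transmetallated (MgBr2, CuBr·SMe2) and displaces the picolinate of F4 in an anti-SN2' reaction with 1,3-chirality transfer. This should give 19 directly, where the route is rejoined.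

Step 4. Insertion into the weakly electrophilic enoate may be slow, the alkenylboronate may protodeboronate, the ester may hydrolyse, or facial discrimination may be poor. The fallback sets the centre by 1,3-chirality transfer instead. It sets out from 6 through the Weinreb amide F1 and the aryl enone F2 described above. CBS reduction with the enantiomeric oxazaborolidine gives the (R)-allylic alcohol F6, and Ac2O with DMAP gives the acetate F7. Ireland–Claisen rearrangement (LiHMDS, Me3SiCl, THF, −78 °C to rt; chair transition state with the aryl group equatorial, then aqueous work-up) gives the (S)-acid F8. Methylation (MeI, K2CO3, DMF) comes back to the route at 11.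

Step 10. The enolisable acetamide may protonate the aryllithium, or metalation may occur elsewhere (at the tertiary allylic carbon, which would erode the stereocentre, or ortho to a side-chain acetal). The fallback delivers the whole cinnamoyl unit with a non-enolisable acyl donor. It sets out from 7: Horner–Wadsworth–Emmons reaction with diethyl [2-(methoxy(methyl)amino)-2-oxoethyl]phosphonate (NaH, THF) gives the cinnamoyl Weinreb amide F9. Aryllithium 20, made from 19 as in step 10, adds to F9 and should give chalcone 22 directly, so the route is rejoined at 22 and step 11 is bypassed.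

**Further compounds**

F1 | step 8 | (2E)-N-methoxy-N-methyl-7-[4-(methoxymethoxy)phenyl]hept-2-enamide | CON(C)C(=O)/C=C/CCCCc1ccc(OCOC)cc1
F2 | step 8 | (2E)-1,7-bis[4-(methoxymethoxy)phenyl]hept-2-en-1-one | COCOc1ccc(cc1)C(=O)/C=C/CCCCc1ccc(OCOC)cc1
F3 | step 8 | (1S,2E)-1,7-bis[4-(methoxymethoxy)phenyl]hept-2-en-1-ol | O[C@H](c1ccc(OCOC)cc1)/C=C/CCCCc1ccc(OCOC)cc1
F4 | step 8 | (1S,2E)-1,7-bis[4-(methoxymethoxy)phenyl]hept-2-en-1-yl pyridine-2-carboxylate | O=C(O[C@H](c1ccc(OCOC)cc1)/C=C/CCCCc1ccc(OCOC)cc1)c1ccccn1
F5 | step 8 | 1-methoxy-3,5-bis(methoxymethoxy)benzene | COCOc1cc(OC)cc(OCOC)c1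
F6 | step 4 | (1R,2E)-1,7-bis[4-(methoxymethoxy)phenyl]hept-2-en-1-ol | O[C@@H](c1ccc(OCOC)cc1)/C=C/CCCCc1ccc(OCOC)cc1
F7 | step 4 | (1R,2E)-1,7-bis[4-(methoxymethoxy)phenyl]hept-2-en-1-yl acetate | CC(=O)O[C@@H](c1ccc(OCOC)cc1)/C=C/CCCCc1ccc(OCOC)cc1
F8 | step 4 | (3S,4E)-3-{4-[4-(methoxymethoxy)phenyl]butyl}-5-[4-(methoxymethoxy)phenyl]pent-4-enoic acid | OC(=O)C[C@@H](/C=C/c1ccc(OCOC)cc1)CCCCc1ccc(OCOC)cc1
F9 | step 10 | (2E)-N-methoxy-N-methyl-3-[4-(methoxymethoxy)phenyl]prop-2-enamide | CON(C)C(=O)/C=C/c1ccc(OCOC)cc1
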